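## The problem

Compound 27 is a cis-fused hydroazulene of the carotane type. Its atoms are labelled C1 (CH carrying the 4-methoxybenzoate), C2, C3 (quaternary, methyl), C7 (ring-fusion carbinol), C8, C9 and C10 (methyl carbinol) round the seven-membered ring, with C4, C5 and C6 (CH carrying isopropyl) completing the five-membered ring; β is the face of the C3 methyl group. The rings share the C3–C7 bond, and both of its ends are fully substituted, so the fusion must be made by a reaction that tolerates two adjacent quaternary centres. There are five stereocentres: the C3 methyl, C7 hydroxyl, C6 isopropyl and C1 ester oxygen are all β, and the C10 hydroxyl is α, trans to the C1 oxygen. C3 can dictate C7 if the fusion is closed intramolecularly; the C3/C7 pair can then bias the five-membered ring for C6 and the chair of a six-membered ring for C1, and C1 can direct C10. The C7 and C10 tertiary alcohols sit 1,4 across the seven-membered ring and will dehydrate or close a transannular ether under acid. The C7 hydroxyl is β to a carbonyl in every hydrindanone intermediate (retro-aldol, elimination), and the aryl ester does not survive hydride, hydroxide or prolonged fluoride, so it must come last. The enabling feature is that C9 is an unsubstituted methylene between C8 and the oxygenated C10: without it, C1–C2–C3–C7–C8–C10 is the six-membered ring of a cis-hydrindan-5-one, a ring system open to an enantioselective amine-catalysed aldol, so the seven-membered ring can be reached by inserting one carbon next to the C10 carbonyl.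

## Retrosynthesis

**Ester C–O bond (27 to 25 and 26).** Triol 25 has only one secondary hydroxyl (C1); the C7 and C10 hydroxyls are tertiary and hindered. Acylation with acid chloride 26 therefore needs no protecting group, and placing it last keeps the ester away from all hydride, base and fluoride steps.

**C10 carbinol (25 back to 21 through 24, 23 and 22).** The C10–CH3 bond is not cut directly. A methyl nucleophile would approach ketone 21 anti to the C1 silyloxy group and give the cis diol. Instead the carbon is introduced as an exocyclic methylene (22), oxygen is delivered anti to the C1 silyloxy group by a peracid (23), and hydride opens the epoxide at its CH2 terminus (24). Precursor 21 lacks one stereocentre and one carbon; the forward sequence asks only for facial selectivity next to an existing stereocentre.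

**C8–C9 and C9–C10 (21 to 18 and 19).** This is the key cut. Removing the methylene C9 contracts the seven-membered ring to the cyclohexanone ring of cis-hydrindanone 18. Other cuts of the seven-membered ring (C1–C2, C2–C3, C1–C10) would require building a cycloheptane next to two quaternary centres. This cut hands the problem to six-membered-ring chemistry, where the ring fusion comes from an aldol reaction. The forward reaction, homologation with silyl diazoalkane 19, must make C8 migrate and not C1; the C1 silyloxy group, which the target needs anyway, is the control element.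

**C1–O (18 back to 13 through 17 and 14).** The C1 oxygen is installed by enol ether oxidation of the C10 ketone. Doing this on the saturated cis-fused ketone, and not on an enone, lets the chair of the six-membered ring place the new C–O bond β and equatorial. Precursor 13 has one stereocentre fewer. The forward reaction needs enolisation toward C1, away from the neopentyl C8.

**C4 oxygen and C6–H (13 back to 9 through 12 and 10).** The C4 carbonyl is a vestige of the aldol entry; it is used to bring in the isopropyl group and then removed by hydrazone reduction. C6 is set by adding hydrogen to a C5=C6 enone and not by adding the isopropyl nucleophile: any reagent should reach C6 from the α face, opposite the C7 silyloxy and C3 methyl groups. That face is wrong for an incoming isopropyl but right for an incoming hydrogen.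

**C6–isopropyl (9 to 6 and 7 through 8).** Conjugate addition of Grignard reagent 7 to cyclopentenone 6, followed by re-oxidation, attaches the three carbons without any stereochemical demand. Precursor 6 has no isopropyl group and no C6 stereocentre.

**C5=C6 unsaturation and masking (6 back to 2 through 5 and 4).** The C4 ketone can enolise only toward C5, so dehydrogenation is regiochemically unambiguous. The six-ring ketone must be masked as a ketal and the C7 hydroxyl silylated first. Ketol 2 carries no protecting group.

**C7–C8 (2 to 1).** The intramolecular aldol of achiral triketone 1 under catalysis by the unnatural enantiomer of the amino-acid catalyst closes the six-membered ring and sets C3 and C7 together. The cis fusion is enforced by the tether. One step from an achiral compound gives both quaternary centres in the required absolute sense.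

## Roads not taken

**Alternative 1: Buchner ring expansion of an anisole.** The cut is C2–C3 and C3–C7. The α-methyl diazoketone A2 would be decomposed with Rh2(OAc)4 or a copper bis(oxazoline) catalyst; the carbenoid cyclopropanates the ipso–ortho bond of the anisyl ring and the norcaradiene opens to cycloheptatriene A1. This closes the five-membered ring, creates the quaternary C3 and converts a benzene ring into the seven-membered ring in one step. Its merit is brevity: A1 holds all fifteen skeletal carbons after very few steps, and its methoxy group marks C10. In speed to the bicyclic skeleton it is clearly better than the chosen plan.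

Its weak points lie after the key step and in the step itself:
- α-Alkyl diazoketones tend to undergo 1,2-hydride shift to the enone instead of the cycloaddition.
- C3 must be set relative to a remote benzylic C6 or by catalyst control on a substrate that already has a stereocentre.
- A1 is a triene ketone with no C7 oxygen; the C7 hydroxyl (cis to methyl), the C1 oxygen and the saturation of two further double bonds would all have to be introduced regio- and stereoselectively on a flexible cycloheptatriene.
- The C4 carbonyl still has to be removed.

The chosen plan is longer, but every stereocentre is set by a substrate-controlled event on a rigid cis-hydrindane, and the oxygen pattern at C1, C7 and C10 is built in rather than retrofitted.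

**Alternative 2: Reversible aldol annulation setting C6 and C7.** The cut is C6–C7. Cycloheptenone A4, with the C3 quaternary centre and a 4-oxopentyl side chain, would be cyclised under equilibrating base to the β-hydroxy ketone A3, with acetyl, hydroxyl and angular methyl all cis. For the C6/C7 relationship this is as good as or better than the chosen plan: the two centres are set together and the process is self-correcting, whereas the chosen plan needs four steps (5 to 8) and relies on a facial preference in step 7. C4 is never oxygenated, and no ring expansion is needed.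

Its weak points:
- A4 needs its own enantioselective construction of an α-quaternary cycloheptenone, which costs several steps.
- The aldol has competing enolisation sites: the methyl of the side-chain ketone and C8 of the ring ketone.
- The tertiary aldol A3 can revert or dehydrate.
- The acetyl group still has to become isopropyl.
- The C1=C10 alkene must be turned into the trans diol monoester with facial control exerted only from the distant ring fusion, with a free or protected C7 hydroxyl placed to attack a C10 epoxide transannularly.

The chosen plan sets against this the absolute configuration from a single proline-catalysed step on a simple triketone, and a C1 stereocentre installed on a rigid six-membered ring that then directs C10 from the adjacent position.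

**Alternative 3: Enzymatic cyclisation of farnesyl diphosphate.** A carotol-type sesquiterpene synthase would ionise farnesyl diphosphate A6, close both rings and quench the C7 cation with water to give A5. In step economy nothing chemical competes: both rings and three stereocentres come from one operation, with enzyme-controlled absolute configuration.

Its weak points:
- It depends on access to an enzyme with exactly the C3/C6/C7 outcome of the target, on expression and fermentation capacity, and on supply of A6.
- The remaining chemistry from A5 is the least controlled part: oxidising the C1=C10 alkene to the trans diol monoester next to a free C7 hydroxyl invites transannular ether formation, and the face of oxidation is governed only remotely.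

The chosen plan is much longer but needs no biocatalyst, and it handles the C1/C10 diol with the C7 oxygen silylated and with C1 already in place.

Key step: step 13

Assumption: triketone 1 is purchased; it is otherwise the one-step Michael adduct of 2-methylcyclopentane-1,3-dione and but-3-en-2-one.

Remark: the configuration at C6 in compound 8 is left undefined because it is erased in step 6.

## Route

Step 1
Reactants: 1 2-methyl-2-(3-oxobutyl)cyclopentane-1,3-dione
Product: 2 (3aR,7aR)-3a-hydroxy-7a-methylhexahydro-1H-indene-1,5(4H)-dione (cis-fused ketol; C4 and C10 ketones; C7 OH and C3 CH3 β)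
Conditions: D-proline (3 mol%), DMF, rt
Reagents that add atoms: none
Why: Hajos–Parrish intramolecular aldol under enamine catalysis; the side-chain enamine adds to one of the two enantiotopic ring carbonyls, and the tether can only close the cis-fused hydrindane, so C3 and C7 are set together (D-proline should give the mirror image of the classical L-proline ketol); crystallisation should raise the enantiomeric purity.

Step 2
Reactants: 2 (3aR,7aR)-3a-hydroxy-7a-methylhexahydro-1H-indene-1,5(4H)-dione
Product: 4 7a'-methyl-3a'-(trimethylsilyloxy)hexahydrospiro[1,3-dioxolane-2,5'-inden]-1'(4'H)-one (C10 dioxolane; C4 ketone; C7 OSiMe3 β), via C7-O-trimethylsilyl diketone 3 (not isolated)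
Conditions: TMSOTf (1.25 equiv), 2,6-lutidine (1.05 equiv), CH2Cl2, −78 °C; then TMSOCH2CH2OTMS (1.5 equiv), −78 → −30 °C
Reagents that add atoms: trimethylsilyl trifluoromethanesulfonate, C[Si](C)(C)OS(=O)(=O)C(F)(F)F; 1,2-bis(trimethylsilyloxy)ethane, C[Si](C)(C)OCCO[Si](C)(C)C
Why: Silyl triflate silylation of the tertiary alcohol, then Noyori ketalisation catalysed by the remaining TMSOTf; the unhindered six-ring ketone reacts while the C4 ketone next to the quaternary C3 does not, and the low temperature and the silyl cap should suppress β-elimination to the enone.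

Step 3
Reactants: 4 7a'-methyl-3a'-(trimethylsilyloxy)hexahydrospiro[1,3-dioxolane-2,5'-inden]-1'(4'H)-one
Product: 5 C4 trimethylsilyl enol ether of 4 (C4=C5; C7 OSiMe3 β; C10 dioxolane)
Conditions: LDA (1.2 equiv), THF, −78 °C; TMSCl, Et3N, −78 → 0 °C
Reagents that add atoms: chlorotrimethylsilane, C[Si](C)(C)Cl
Why: Kinetic enolate formation and O-silylation; the C4 ketone has α-hydrogens only at C5 because C3 is quaternary, so a single enol ether should form.

Step 4
Reactants: 5 C4 trimethylsilyl enol ether of 4
Product: 6 7a'-methyl-3a'-(trimethylsilyloxy)-3a',4',7',7a'-tetrahydrospiro[1,3-dioxolane-2,5'-inden]-1'(6'H)-one (C5=C6 cyclopentenone; C7 OSiMe3 β)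
Conditions: Pd(OAc)2 (1.05 equiv), MeCN, rt
Reagents that add atoms: none
Why: Ito–Saegusa oxidation; the silyl enol ether transmetalates to a palladium enolate and β-hydride elimination from C6, the only β-hydrogen site, gives the cyclopentenone.

Step 5
Reactants: 6 C5=C6 cyclopentenone; 7 isopropylmagnesium chloride
Product: 8 C4 trimethylsilyl enol ether carrying isopropyl at C6 (C4=C5; C7 OSiMe3 β; C6 configuration undefined)
Conditions: 7 (2 equiv), CuBr·SMe2 (20 mol%), TMSCl (3 equiv), HMPA, THF, −78 → −40 °C; Et3N
Reagents that add atoms: isopropylmagnesium chloride (compound 7), CC(C)[Mg]Cl; chlorotrimethylsilane, C[Si](C)(C)Cl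
Why: Copper-catalysed conjugate addition of a Grignard reagent accelerated by TMSCl, with the enolate trapped as its silyl enol ether; γ-silyloxy cyclopentenones add cuprates without loss of the oxygen, and the face of attack does not matter because C6 becomes sp2 again in step 6.

Step 6
Reactants: 8 C4 trimethylsilyl enol ether carrying isopropyl at C6
Product: 9 3'-isopropyl-7a'-methyl-3a'-(trimethylsilyloxy)-3a',4',7',7a'-tetrahydrospiro[1,3-dioxolane-2,5'-inden]-1'(6'H)-one (C5=C6 enone with isopropyl on C6)
Conditions: Pd(OAc)2 (1.05 equiv), MeCN, rt → 40 °C
Reagents that add atoms: none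
Why: Second Ito–Saegusa oxidation; β-hydride elimination can only take the C6 hydrogen, giving the β-isopropyl enone (conjugate addition then re-oxidation is a standard way to β-alkylate an enone).

Step 7
Reactants: 9 C5=C6 enone with isopropyl on C6
Product: 10 3'-isopropyl-7a'-methyl-3a'-(trimethylsilyloxy)hexahydrospiro[1,3-dioxolane-2,5'-inden]-1'(4'H)-one (C6 isopropyl β; C7 OSiMe3 β; C3 CH3 β)
Conditions: H2 (3 atm), 10% Pd/C, EtOAc, rt
Reagents that add atoms: none
Why: Heterogeneous hydrogenation of the enone C=C; hydrogen should add to C6 from the α face, opposite the C7 trimethylsilyloxy group on the neighbouring carbon and the angular methyl, which places the isopropyl β and cis to the C7 oxygen; the alcohol is kept silylated so that no hydroxyl-directed delivery from the β face can occur.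

Step 8
Reactants: 10 C6β-isopropyl C4 ketone
Product: 12 3a'-hydroxy-3'-isopropyl-7a'-methyloctahydrospiro[1,3-dioxolane-2,5'-indene] (C4 now CH2; C7 OH free; C10 dioxolane), via C4 hydrazone 11 (not isolated)
Conditions: N2H4·H2O, diethylene glycol, 130 °C; then KOH, 200 °C
Reagents that add atoms: none
Why: Wolff–Kishner reduction (Huang-Minlon procedure); the hydrazone is formed before base is added so that the β-oxygenated ketone never meets hot hydroxide as a free carbonyl, the dioxolane is base-stable, the silyl ether is cleaved in the basic medium, and C6 is β to the carbonyl and cannot epimerise.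

Step 9
Reactants: 12 deoxygenated hydroxy ketal
Product: 13 3a-hydroxy-7a-methyl-3-(propan-2-yl)octahydro-5H-inden-5-one (C3 CH3, C7 OH and C6 isopropyl all β)
Conditions: PPTS, acetone–H2O (9:1), 50 °C
Reagents that add atoms: water, O
Why: Mild acid-catalysed ketal hydrolysis; pyridinium tosylate is a weak enough acid that the tertiary β-hydroxy ketone should not dehydrate at this temperature.

Step 10
Reactants: 13 3a-hydroxy-7a-methyl-3-(propan-2-yl)octahydro-5H-inden-5-one
Product: 14 7a-methyl-3-(propan-2-yl)-3a,5-bis(trimethylsilyloxy)-2,3,3a,4,7,7a-hexahydro-1H-indene (C10=C1 silyl enol ether; C7 OSiMe3 β)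
Conditions: TMSOTf (2.5 equiv), Et3N (4 equiv), CH2Cl2, −78 → 0 °C
Reagents that add atoms: trimethylsilyl trifluoromethanesulfonate, C[Si](C)(C)OS(=O)(=O)C(F)(F)F
Why: Soft enolisation with silyl triflate and amine, which also silylates the hindered tertiary alcohol; the proton should be removed at C1 and not at C8, because C8 is neopentyl (flanked by the fully substituted C7) and β to the silyloxy group.

Step 11
Reactants: 14 C10=C1 silyl enol ether
Product: 17 6-hydroxy-7a-methyl-3-(propan-2-yl)-3a-(trimethylsilyloxy)octahydro-5H-inden-5-one (C1 OH β; C10 ketone), via silyloxy epoxide 15 (not isolated), via C1-trimethylsilyloxy ketone 16 (not isolated)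
Conditions: mCPBA, NaHCO3, CH2Cl2, −20 → 0 °C; then 10% aq. citric acid, THF, 0 °C
Reagents that add atoms: 3-chloroperoxybenzoic acid, OOC(=O)c1cccc(Cl)c1
Why: Rubottom oxidation (epoxidation of the enol ether, ring opening with 1,4-silyl shift, selective hydrolysis of the labile secondary α-silyloxy group); in the half-chair that keeps the isopropyl-bearing C6 equatorial on the six-membered ring, the C3–C4 bond is axial on the α face and screens C1 from below, so the peracid should bond to C1 from the β face and the new C–O bond is equatorial.

Step 12
Reactants: 17 C1β-hydroxy ketone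
Product: 18 6-(tert-butyldimethylsilyloxy)-7a-methyl-3-(propan-2-yl)-3a-(trimethylsilyloxy)octahydro-5H-inden-5-one (C1 OTBS β; C7 OSiMe3 β; C6 isopropyl β)
Conditions: TBSOTf (1.3 equiv), 2,6-lutidine, CH2Cl2, −78 → 0 °C
Reagents that add atoms: tert-butyldimethylsilyl trifluoromethanesulfonate, CC(C)(C)[Si](C)(C)OS(=O)(=O)C(F)(F)F
Why: Silyl triflate silylation of a secondary alcohol with a hindered, non-enolising base, so the α-hydroxy ketone is capped without epimerisation or ketol shift.

Step 13
Reactants: 18 C1-OTBS cis-hydrindan-5-one; 19 trimethylsilyldiazomethane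
Product: 21 7-(tert-butyldimethylsilyloxy)-8a-methyl-3-(propan-2-yl)-3a-(trimethylsilyloxy)octahydroazulen-6(1H)-one (C10 ketone; new CH2 C9 between C8 and C10), via C9-trimethylsilyl ketone 20 (not isolated)
Conditions: AlMe3 (1.2 equiv), 19 (1.5 equiv), CH2Cl2, −78 → −20 °C; then wet SiO2, CH2Cl2, rt
Reagents that add atoms: trimethylsilyldiazomethane (compound 19), C[Si](C)(C)C=[N+]=[N-]
Why: AlMe3 activates the C10 carbonyl, the nucleophilic carbon of 19 adds to give an aluminium β-alkoxy diazonium betaine, and loss of N2 is concerted with a 1,2-shift of the ring bond antiperiplanar to the leaving group, so that the new carbon C9 ends bonded to C8 and C10. The closest known reaction type is the Lewis-acid-promoted homologation of cyclic ketones with trimethylsilyldiazomethane, a Tiffeneau–Demjanov-type ring expansion. The seven-membered ring is not closed by a cyclisation but arises by enlargement of the six-membered ring through this 1,2-shift, so no ring-closure mode applies and the cis ring fusion is untouched. No stereocentre is created: C9 becomes a methylene once the C–Si bond of 20 is cleaved on wet silica, and C1, C3, C6 and C7 are spectators. The step needs migration of C8 in preference to C1; the silyloxy-bearing C1 is electron-poor and a poor migrating group, and the betaine rotamer that keeps the bulky Me3Si group away from the OTBS-bearing C1 is the one with C8 anti to N2. A single insertion is expected because the α-silyl ketone 20 is too hindered to add a second molecule of 19. The aprotic, low-temperature conditions should leave the epimerisable C1 and both silyl ethers intact, and the C7 oxygen is kept silylated because a free β-hydroxy ketone would suffer retro-aldol cleavage or elimination with AlMe3.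

Step 14
Reactants: 21 C1-OTBS hydroazulen-6-one
Product: 22 7-(tert-butyldimethylsilyloxy)-8a-methyl-6-methylidene-3-(propan-2-yl)-3a-(trimethylsilyloxy)decahydroazulene (exocyclic C10=CH2)
Conditions: Cp2TiMe2 (3 equiv), toluene, 70 °C, dark
Reagents that add atoms: dimethyltitanocene Cp2TiMe2, C[Ti](C)(C1C=CC=C1)C1C=CC=C1
Why: Petasis methylenation; thermal α-elimination gives Cp2Ti=CH2, which converts the ketone to the alkene through an oxatitanacyclobutane, and the reagent is non-basic, so the C1 stereocentre next to the carbonyl should not epimerise.

Step 15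
Reactants: 22 exocyclic alkene
Product: 23 spiro-epoxide of 22 (C10 epoxide oxygen α and anti to the C1 OTBS; epoxide CH2 β)
Conditions: mCPBA, NaHCO3, CH2Cl2, 0 °C
Reagents that add atoms: 3-chloroperoxybenzoic acid, OOC(=O)c1cccc(Cl)c1
Why: Prilezhaev epoxidation of a 1,1-disubstituted alkene; A(1,3) strain with the exocyclic methylene turns the C1 silyloxy group pseudoaxial, so the peracid should approach from the opposite (α) face and place the oxygen trans to the C1 oxygen.

Step 16
Reactants: 23 spiro-epoxide
Product: 24 7-(tert-butyldimethylsilyloxy)-6,8a-dimethyl-3-(propan-2-yl)-3a-(trimethylsilyloxy)decahydroazulen-6-ol (C10 OH α; C10 CH3 β)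
Conditions: LiEt3BH, THF, 0 °C → rt
Reagents that add atoms: none
Why: SN2 hydride opening of the epoxide at its unhindered CH2 terminus, which turns that carbon into the C10 methyl and leaves the C10–O bond and its configuration untouched.

Step 17
Reactants: 24 bis-silyl tertiary alcohol
Product: 25 (3R,3aS,6R,7R,8aR)-6,8a-dimethyl-3-(propan-2-yl)decahydroazulene-3a,6,7-triol
Conditions: TBAF, THF, rt → 45 °C
Reagents that add atoms: none
Why: Fluoride desilylation of both silyl ethers; no acid is used, so the 1,4-related tertiary C7 and C10 alcohols cannot dehydrate or close a transannular ether.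

Step 18
Reactants: 25 triol; 26 4-methoxybenzoyl chloride
Product: 27 (3R,3aS,6R,7R,8aR)-3a,6-dihydroxy-6,8a-dimethyl-3-(propan-2-yl)decahydroazulen-7-yl 4-methoxybenzoate
Conditions: 26 (1.3 equiv), Et3N, DMAP (cat.), CH2Cl2, 0 °C → rt
Reagents that add atoms: 4-methoxybenzoyl chloride (compound 26), COc1ccc(C(Cl)=O)cc1
Why: DMAP-catalysed acylation; only the secondary C1 hydroxyl should react, because the C7 and C10 hydroxyls are tertiary and flanked by quaternary centres.

## Compound list

1 | 2-methyl-2-(3-oxobutyl)cyclopentane-1,3-dione | CC(=O)CCC1(C)C(=O)CCC1=O | starting material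
2 | (3aR,7aR)-3a-hydroxy-7a-methylhexahydro-1H-indene-1,5(4H)-dione (cis-fused ketol) | O=C1CC[C@@]2(C)C(=O)CC[C@@]2(O)C1 | intermediate
3 | (3aR,7aR)-7a-methyl-3a-(trimethylsilyloxy)hexahydro-1H-indene-1,5(4H)-dione | O=C1CC[C@@]2(C)C(=O)CC[C@@]2(O[Si](C)(C)C)C1 | intermediate (not isolated)
4 | 7a'-methyl-3a'-(trimethylsilyloxy)hexahydrospiro[1,3-dioxolane-2,5'-inden]-1'(4'H)-one (methyl and silyloxy cis) | O1CCOC12CC[C@@]3(C)C(=O)CC[C@@]3(O[Si](C)(C)C)C2 | intermediate
5 | 7a'-methyl-1',3a'-bis(trimethylsilyloxy)-3',3a',4',6',7',7a'-hexahydrospiro[1,3-dioxolane-2,5'-indene] (C4=C5 enol ether) | O1CCOC12CC[C@@]3(C)C(O[Si](C)(C)C)=CC[C@@]3(O[Si](C)(C)C)C2 | intermediate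
6 | 7a'-methyl-3a'-(trimethylsilyloxy)-3a',4',7',7a'-tetrahydrospiro[1,3-dioxolane-2,5'-inden]-1'(6'H)-one (C5=C6 enone) | O1CCOC12CC[C@@]3(C)C(=O)C=C[C@@]3(O[Si](C)(C)C)C2 | intermediate
7 | isopropylmagnesium chloride | CC(C)[Mg]Cl | starting material
8 | 3'-isopropyl-7a'-methyl-1',3a'-bis(trimethylsilyloxy)-3',3a',4',6',7',7a'-hexahydrospiro[1,3-dioxolane-2,5'-indene] (C6 configuration undefined) | O1CCOC12CC[C@@]3(C)C(O[Si](C)(C)C)=CC(C(C)C)[C@@]3(O[Si](C)(C)C)C2 | intermediate
9 | 3'-isopropyl-7a'-methyl-3a'-(trimethylsilyloxy)-3a',4',7',7a'-tetrahydrospiro[1,3-dioxolane-2,5'-inden]-1'(6'H)-one | O1CCOC12CC[C@@]3(C)C(=O)C=C(C(C)C)[C@@]3(O[Si](C)(C)C)C2 | intermediate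
10 | 3'-isopropyl-7a'-methyl-3a'-(trimethylsilyloxy)hexahydrospiro[1,3-dioxolane-2,5'-inden]-1'(4'H)-one (isopropyl, silyloxy and methyl all β) | O1CCOC12CC[C@@]3(C)C(=O)C[C@H](C(C)C)[C@@]3(O[Si](C)(C)C)C2 | intermediate
11 | C4 hydrazone of 10 | O1CCOC12CC[C@@]3(C)C(=NN)C[C@H](C(C)C)[C@@]3(O[Si](C)(C)C)C2 | intermediate (not isolated)
12 | 3a'-hydroxy-3'-isopropyl-7a'-methyloctahydrospiro[1,3-dioxolane-2,5'-indene] (isopropyl, hydroxyl and methyl all β) | O1CCOC12CC[C@@]3(C)CC[C@H](C(C)C)[C@@]3(O)C2 | intermediate
13 | 3a-hydroxy-7a-methyl-3-(propan-2-yl)octahydro-5H-inden-5-one (isopropyl, hydroxyl and methyl all β) | O=C1CC[C@@]2(C)CC[C@H](C(C)C)[C@@]2(O)C1 | intermediate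
14 | 7a-methyl-3-(propan-2-yl)-3a,5-bis(trimethylsilyloxy)-2,3,3a,4,7,7a-hexahydro-1H-indene (C10=C1 enol ether) | C[Si](C)(C)OC1=CC[C@@]2(C)CC[C@H](C(C)C)[C@@]2(O[Si](C)(C)C)C1 | intermediate
15 | C1–C10 β-epoxide of 14 (silyloxy epoxide) | C[Si](C)(C)O[C@@]12O[C@@H]1C[C@@]3(C)CC[C@H](C(C)C)[C@@]3(O[Si](C)(C)C)C2 | intermediate (not isolated)
16 | 7a-methyl-3-(propan-2-yl)-3a,6-bis(trimethylsilyloxy)octahydro-5H-inden-5-one (C1 OSiMe3 β) | C[Si](C)(C)O[C@@H]1C[C@@]2(C)CC[C@H](C(C)C)[C@@]2(O[Si](C)(C)C)CC1=O | intermediate (not isolated)
17 | 6-hydroxy-7a-methyl-3-(propan-2-yl)-3a-(trimethylsilyloxy)octahydro-5H-inden-5-one (C1 OH β) | O[C@@H]1C[C@@]2(C)CC[C@H](C(C)C)[C@@]2(O[Si](C)(C)C)CC1=O | intermediate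
18 | 6-(tert-butyldimethylsilyloxy)-7a-methyl-3-(propan-2-yl)-3a-(trimethylsilyloxy)octahydro-5H-inden-5-one (all four substituents β) | CC(C)(C)[Si](C)(C)O[C@@H]1C[C@@]2(C)CC[C@H](C(C)C)[C@@]2(O[Si](C)(C)C)CC1=O | intermediate
19 | trimethylsilyldiazomethane | C[Si](C)(C)C=[N+]=[N-] | starting material
20 | 7-(tert-butyldimethylsilyloxy)-8a-methyl-3-(propan-2-yl)-5-(trimethylsilyl)-3a-(trimethylsilyloxy)octahydroazulen-6(1H)-one (C9 configuration undefined) | CC(C)(C)[Si](C)(C)O[C@@H]1C[C@@]2(C)CC[C@H](C(C)C)[C@@]2(O[Si](C)(C)C)CC([Si](C)(C)C)C1=O | intermediate (not isolated)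
21 | 7-(tert-butyldimethylsilyloxy)-8a-methyl-3-(propan-2-yl)-3a-(trimethylsilyloxy)octahydroazulen-6(1H)-one | CC(C)(C)[Si](C)(C)O[C@@H]1C[C@@]2(C)CC[C@H](C(C)C)[C@@]2(O[Si](C)(C)C)CCC1=O | intermediate
22 | 7-(tert-butyldimethylsilyloxy)-8a-methyl-6-methylidene-3-(propan-2-yl)-3a-(trimethylsilyloxy)decahydroazulene | CC(C)(C)[Si](C)(C)O[C@@H]1C[C@@]2(C)CC[C@H](C(C)C)[C@@]2(O[Si](C)(C)C)CCC1=C | intermediate
23 | spiro-epoxide of 22 at C10 (epoxide oxygen α, CH2 β) | CC(C)(C)[Si](C)(C)O[C@@H]1C[C@@]2(C)CC[C@H](C(C)C)[C@@]2(O[Si](C)(C)C)CC[C@@]13OC3 | intermediate
24 | 7-(tert-butyldimethylsilyloxy)-6,8a-dimethyl-3-(propan-2-yl)-3a-(trimethylsilyloxy)decahydroazulen-6-ol (C10 OH α) | CC(C)(C)[Si](C)(C)O[C@@H]1C[C@@]2(C)CC[C@H](C(C)C)[C@@]2(O[Si](C)(C)C)CC[C@@]1(C)O | intermediate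
25 | (3R,3aS,6R,7R,8aR)-6,8a-dimethyl-3-(propan-2-yl)decahydroazulene-3a,6,7-triol | O[C@@H]1C[C@@]2(C)CC[C@H](C(C)C)[C@@]2(O)CC[C@@]1(C)O | intermediate
26 | 4-methoxybenzoyl chloride | COc1ccc(C(Cl)=O)cc1 | starting material
27 | (3R,3aS,6R,7R,8aR)-3a,6-dihydroxy-6,8a-dimethyl-3-(propan-2-yl)decahydroazulen-7-yl 4-methoxybenzoate | COc1ccc(C(=O)O[C@@H]2C[C@@]3(C)CC[C@H](C(C)C)[C@@]3(O)CC[C@@]2(C)O)cc1 | target

## Step count and least certain steps

Total step count: 18. Longest linear sequence: 18 steps (1 to 27); the route is fully linear.

**Step 13 (key step).** The most likely failures are competing migration of C1, slow addition of 19 to a carbonyl flanked by a silyloxy methine and a neopentyl methylene, and transfer of a methyl group from AlMe3 to the activated ketone. All three come from the crowding around C10. The fallback fixes the site of insertion by the position of an enol ether instead of by migratory aptitude. It sets out from 18. Kinetic deprotonation at C8 (LDA, then TMSCl; the oxygenated α-carbon C1 is deprotonated more slowly) should give the C8=C10 silyl enol ether F1. Cyclopropanation with Et2Zn and CH2I2 gives the siloxycyclopropane F2. Oxidative opening with FeCl3 in DMF cleaves the internal cyclopropane bond to the ring-enlarged β-chloro ketone F3. NaOAc in methanol eliminates HCl to the cycloheptenone F4, and hydrogenation over Pd/C gives 21, where the route is rejoined.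

**Step 7.** Hydrogen may be delivered to the β face, because the two faces of C6 differ only in a silyloxy group against a ring methylene on C7, and the α face is the concave side of the cis-hydrindane. The fallback forms the C6–C bond under direction by the C7 oxygen instead of the C6–H bond. It sets out from 6. K2CO3 in methanol frees the hydroxy enone F5. Its magnesium alkoxide (made with tert-butylmagnesium chloride) should deliver excess isopropylmagnesium chloride to C6 on the face of the oxygen (alkoxide-directed conjugate addition), giving the hydroxy ketone F6 with isopropyl cis to the C7 hydroxyl. F6 is submitted to the conditions of step 8 and returns to the route at 12.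

**Step 8.** Hydrazone formation at the neopentyl C4 carbonyl may be slow. If the silyl ether is lost first, hot base can open the β-oxy ketone by retro-aldol cleavage of the C3–C7 bond. The fallback avoids condensation at C4 and strong base at high temperature. It sets out from 10. KHMDS and PhNTf2 give the C4 enol triflate F7 (C4=C5). Palladium-catalysed formate reduction (Pd(OAc)2, PPh3, HCO2H, Bu3N) gives the cyclopentene F8. Hydrogenation over Pd/C gives the saturated silyl ether F9, and aqueous HCl in THF removes the dioxolane and the silyl ether together to give 13, where the route is rejoined.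

**Step 11.** The peracid may attack the α face of the enol ether, because the preference depends on which half-chair of the six-membered ring reacts. Some enolisation toward C8 in step 10 would add a regioisomeric ketol. The fallback corrects C1 by stereospecific inversion instead of relying on the facial preference. It sets out from 14. If the oxidation gives the C1 epimer F10 (C1 OH α), a Mitsunobu reaction with 4-nitrobenzoic acid (PPh3, diisopropyl azodicarboxylate) inverts C1 to the β 4-nitrobenzoate F11. Brief methanolysis with K2CO3 gives 17, where the route is rejoined.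

**Step 15.** Facial selectivity may be poor or reversed in the conformationally mobile seven-membered ring, since the argument rests on the C1 silyloxy group being pseudoaxial. The fallback uses the complementary polarity: a face that is open to an electrophilic oxygen is also open to a carbon nucleophile. It sets out from 21. If the β face of C10 proves the accessible one, addition of MeLi with CeCl3 to ketone 21 from that face should place the methyl β and the hydroxyl α. This gives 24 directly, where the route is rejoined; the fallback makes no new compound (F0).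

## Further compounds

F1 | step 13 | C8=C10 trimethylsilyl enol ether of 18 | CC(C)(C)[Si](C)(C)O[C@@H]1C[C@@]2(C)CC[C@H](C(C)C)[C@@]2(O[Si](C)(C)C)C=C1O[Si](C)(C)C
F2 | step 13 | siloxycyclopropane from F1 (CH2 bridging C8 and C10; new centres undefined) | CC(C)(C)[Si](C)(C)O[C@@H]1C[C@@]2(C)CC[C@H](C(C)C)[C@@]2(O[Si](C)(C)C)C3CC13O[Si](C)(C)C
F3 | step 13 | C8-chloro derivative of 21 (β-chloro cycloheptanone) | CC(C)(C)[Si](C)(C)O[C@@H]1C[C@@]2(C)CC[C@H](C(C)C)[C@@]2(O[Si](C)(C)C)C(Cl)CC1=O
F4 | step 13 | C8=C9 enone corresponding to 21 | CC(C)(C)[Si](C)(C)O[C@@H]1C[C@@]2(C)CC[C@H](C(C)C)[C@@]2(O[Si](C)(C)C)C=CC1=O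
F5 | step 7 | 3a'-hydroxy-7a'-methyl-3a',4',7',7a'-tetrahydrospiro[1,3-dioxolane-2,5'-inden]-1'(6'H)-one | O1CCOC12CC[C@@]3(C)C(=O)C=C[C@@]3(O)C2
F6 | step 7 | 3a'-hydroxy-3'-isopropyl-7a'-methylhexahydrospiro[1,3-dioxolane-2,5'-inden]-1'(4'H)-one (isopropyl cis to hydroxyl) | O1CCOC12CC[C@@]3(C)C(=O)C[C@H](C(C)C)[C@@]3(O)C2
F7 | step 8 | C4 enol triflate of 10 (C4=C5) | O1CCOC12CC[C@@]3(C)C(OS(=O)(=O)C(F)(F)F)=C[C@H](C(C)C)[C@@]3(O[Si](C)(C)C)C2
F8 | step 8 | C4=C5 alkene from F7 | O1CCOC12CC[C@@]3(C)C=C[C@H](C(C)C)[C@@]3(O[Si](C)(C)C)C2
F9 | step 8 | C7 trimethylsilyl ether of 12 | O1CCOC12CC[C@@]3(C)CC[C@H](C(C)C)[C@@]3(O[Si](C)(C)C)C2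
F10 | step 11 | C1 epimer of 17 (C1 OH α) | O[C@H]1C[C@@]2(C)CC[C@H](C(C)C)[C@@]2(O[Si](C)(C)C)CC1=O
F11 | step 11 | 4-nitrobenzoate of 17 (C1 ester β) | O=C(O[C@@H]1C[C@@]2(C)CC[C@H](C(C)C)[C@@]2(O[Si](C)(C)C)CC1=O)c1ccc(cc1)[N+](=O)[O-]
F0 | step 15 | none | none
A1 | alternative 1 | 6-methoxy-8a-methyl-3-(propan-2-yl)-3,8a-dihydroazulen-1(2H)-one | C1=C[C@@]2(C)C(=O)C[C@H](C(C)C)C2=CC=C1OC
A2 | alternative 1 | 2-diazo-5-(4-methoxyphenyl)-6-methylheptan-3-one (C6 configuration of the target) | CC(=[N+]=[N-])C(=O)C[C@H](C(C)C)c1ccc(OC)cc1
A3 | alternative 2 | 1-[3a-hydroxy-6,8a-dimethyl-1,2,3,3a,4,5,8,8a-octahydroazulen-3-yl]ethan-1-one (acetyl, hydroxyl and methyl cis) | CC1=CC[C@@]2(C)CC[C@H](C(C)=O)[C@@]2(O)CC1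
A4 | alternative 2 | 2,5-dimethyl-2-(4-oxopentyl)cyclohept-4-en-1-one | CC1=CC[C@@](C)(CCCC(C)=O)C(=O)CC1
A5 | alternative 3 | 6,8a-dimethyl-3-(propan-2-yl)-2,3,4,5,8,8a-hexahydro-1H-azulen-3a-ol (dauc-8-en-5-ol) | CC1=CC[C@@]2(C)CC[C@H](C(C)C)[C@@]2(O)CC1
A6 | alternative 3 | (2E,6E)-farnesyl diphosphate | CC(C)=CCC/C(C)=C/CC/C(C)=C/COP(=O)(O)OP(=O)(O)O
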